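**Strategy.** The route rests on cutting the bond between C5 of the benzene ring (ring A, para to the furan oxygen O1) and the acyloxy-bearing benzylic carbon of the side chain. That carbon is at the aldehyde oxidation level and carries the angelate, so it is brought in as racemic 1-chloroethyl angelate, an electrophile, and joined to the electrophilic aryl iodide by a nickel-catalysed enantioconvergent reductive cross-coupling. One operation forms the aryl–alkyl bond, sets the (R) benzylic centre and delivers the intact Z ester. The iodide partner, the complete trans-(2R,3S)-3-acetoxy-2-isopropenyl-dihydrobenzofuran (ring B), comes from a proline 5-enolexo aldol, methylenation and Mitsunobu inversion; late allylic oxidation gives the enal.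

Key step: step 6

Assumption: 1-chloroethyl chlorosulfate is taken as a purchasable reagent; the sense of induction of the bioxazoline ligand of step 6 is to be confirmed first in a model coupling of 9 with 4-iodoanisole, and the (4R,4'R) ligand is used instead should the model deliver the (S) ester.

**Step 1**
Reactants: 1 2-hydroxy-5-iodobenzaldehyde; 2 chloroacetone (1-chloropropan-2-one)
Product: 3 5-iodo-2-(2-oxopropoxy)benzaldehyde
Conditions: K2CO3, KI (cat.), DMF, 0 °C to rt
Reagents that add atoms: none
Why: Williamson O-alkylation of the acidic salicylaldehyde phenoxide by the α-chloro ketone (iodide-relayed) is fast at room temperature, where the base-mediated aldol/dehydration to the benzofuran (Rap–Stoermer reaction), which needs heat, should stay behind.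

**Step 2**
Reactants: 3 5-iodo-2-(2-oxopropoxy)benzaldehyde
Product: 4 1-[(2S,3R)-3-hydroxy-5-iodo-2,3-dihydro-1-benzofuran-2-yl]ethan-1-one (cis)
Conditions: (S)-proline (30 mol%), DMF, rt
Reagents that add atoms: none
Why: Proline-catalysed intramolecular (5-enolexo) aldol addition, in which the enamine formed on the oxygen-bearing methylene attacks the ortho aldehyde through a carboxylic-acid hydrogen-bonded transition state; for O-acetonyl salicylaldehydes this mode is known to close ring B cis and should set C2 as S and C3 as R.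

**Step 3**
Reactants: 4 1-[(2S,3R)-3-hydroxy-5-iodo-2,3-dihydro-1-benzofuran-2-yl]ethan-1-one
Product: 5 (2R,3R)-5-iodo-2-(prop-1-en-2-yl)-2,3-dihydro-1-benzofuran-3-ol (cis)
Conditions: Zn, CH2Br2, TiCl4, THF, −40 to 5 °C (reagent pre-formed); then 4, CH2Cl2, 0 °C to rt; NaHCO3 quench
Reagents that add atoms: dibromomethane, BrCBr
Why: Takai–Lombardo methylenation is non-basic and tolerates free hydroxyl groups and aryl iodides, so the enolisable β-hydroxy ketone should give the isopropenyl group without retro-aldol, C2 epimerisation or dehydration (the C2 descriptor changes from S to R by priority only, not in space).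

**Step 4**
Reactants: 5 (2R,3R)-5-iodo-2-(prop-1-en-2-yl)-2,3-dihydro-1-benzofuran-3-ol
Product: 6 (2R,3S)-5-iodo-2-(prop-1-en-2-yl)-2,3-dihydro-1-benzofuran-3-yl acetate (trans)
Conditions: PPh3, DIAD, AcOH, toluene, −20 °C to rt
Reagents that add atoms: acetic acid, CC(=O)O
Why: Mitsunobu esterification, in which acetate displaces the activated benzylic C3 oxygen by SN2 from the ring face that carries only hydrogens, so C3 is inverted (R to S), the 2,3-relationship becomes trans and the acetate is installed in the same operation.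

**Step 5**
Reactants: 7 angelic acid ((2Z)-2-methylbut-2-enoic acid); 8 1-chloroethyl chlorosulfate
Product: 9 racemic 1-chloroethyl (2Z)-2-methylbut-2-enoate (1-chloroethyl angelate)
Conditions: NaHCO3, n-Bu4NHSO4 (cat.), CH2Cl2/H2O, 0 °C to rt
Reagents that add atoms: none
Why: Phase-transfer O-alkylation of the carboxylate, with chlorosulfate as the better leaving group, gives the 1-chloroalkyl ester without ever activating the acid, so the Z geometry is not put at risk; the CHCl centre is racemic, which does not matter because it is reset in step 6.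

**Step 6**
Reactants: 6 (2R,3S)-5-iodo-2-(prop-1-en-2-yl)-2,3-dihydro-1-benzofuran-3-yl acetate; 9 racemic 1-chloroethyl angelate (1.5 equiv)
Product: 10 (1R)-1-[(2R,3S)-3-acetoxy-2-(prop-1-en-2-yl)-2,3-dihydro-1-benzofuran-5-yl]ethyl (2Z)-2-methylbut-2-enoate
Conditions: NiBr2·DME (nickel dibromide–1,2-dimethoxyethane, 10 mol%), (4S,4'S)-4,4'-di(heptan-4-yl)-4,4',5,5'-tetrahydro-2,2'-bioxazole (12 mol%), Mn powder, DMA, 5 °C
Reagents that add atoms: none
Why: Zerovalent nickel bearing the chiral bioxazoline adds oxidatively to the C5–I bond, the monovalent nickel halide formed in the cycle abstracts chlorine from 9 to give a planar α-acyloxyalkyl radical, this radical is captured by the divalent aryl nickel species to a trivalent aryl(alkyl)nickel that reductively eliminates the C5–C bond, and Mn returns nickel to the low-valent state. The closest known reaction types are the nickel-catalysed enantioconvergent reductive cross-electrophile coupling of aryl iodides with racemic secondary alkyl halides bearing a radical-stabilising α-substituent and the enantioconvergent nickel coupling of racemic 1-haloalkyl esters. No ring is closed. The new benzylic stereocentre is set (R) by the ligand at the radical-capture and reductive-elimination stage, both enantiomers of 9 converging through the radical, while the remote C2 and C3 centres of ring B should not interfere and make any minor epimer a separable diastereomer. The step needs cross-coupling over homo-coupling and reaction at C–I rather than at the allylic C2–O1 ether or the benzylic C3 acetate, which the fast oxidative addition of the aryl iodide at low temperature and the easy reduction of the oxygen-activated C–Cl bond should secure. The Z angelate should survive because no nickel hydride, acid or base is generated.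

**Step 7**
Reactants: 10 (1R)-1-[(2R,3S)-3-acetoxy-2-(prop-1-en-2-yl)-2,3-dihydro-1-benzofuran-5-yl]ethyl (2Z)-2-methylbut-2-enoate
Product: 11 (1R)-1-[(2R,3S)-3-acetoxy-2-(3-hydroxyprop-1-en-2-yl)-2,3-dihydro-1-benzofuran-5-yl]ethyl (2Z)-2-methylbut-2-enoate
Conditions: SeO2 (30 mol%), t-BuOOH, CH2Cl2, rt
Reagents that add atoms: selenium dioxide, O=[Se]=O; tert-butyl hydroperoxide (terminal oxidant), CC(C)(C)OO
Why: SeO2-catalysed allylic hydroxylation (ene reaction, then [2,3]-sigmatropic shift) should take place at the methyl group of the only electron-rich alkene, since CH3 is preferred over the tertiary C2–H and the conjugated angelate is deactivated; no stereocentre is touched.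

**Step 8**
Reactants: 11 (1R)-1-[(2R,3S)-3-acetoxy-2-(3-hydroxyprop-1-en-2-yl)-2,3-dihydro-1-benzofuran-5-yl]ethyl (2Z)-2-methylbut-2-enoate
Product: 12 (1R)-1-[(2R,3S)-3-acetoxy-2-(3-oxoprop-1-en-2-yl)-2,3-dihydro-1-benzofuran-5-yl]ethyl (2Z)-2-methylbut-2-enoate (target)
Conditions: MnO2 (activated), CH2Cl2, rt
Reagents that add atoms: none
Why: MnO2 oxidises only the primary allylic alcohol to the α-methylene aldehyde under neutral conditions, which should leave the acid-sensitive benzylic acetate and angelate, the Z alkene and all three stereocentres unchanged.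

**Compound list**
1 | 2-hydroxy-5-iodobenzaldehyde | O=Cc1cc(I)ccc1O | starting material
2 | chloroacetone | CC(=O)CCl | starting material
3 | 5-iodo-2-(2-oxopropoxy)benzaldehyde | CC(=O)COc1ccc(I)cc1C=O | intermediate
4 | 1-[(2S,3R)-3-hydroxy-5-iodo-2,3-dihydro-1-benzofuran-2-yl]ethan-1-one | CC(=O)[C@H]1Oc2ccc(I)cc2[C@H]1O | intermediate
5 | (2R,3R)-5-iodo-2-(prop-1-en-2-yl)-2,3-dihydro-1-benzofuran-3-ol | C=C(C)[C@H]1Oc2ccc(I)cc2[C@H]1O | intermediate
6 | (2R,3S)-5-iodo-2-(prop-1-en-2-yl)-2,3-dihydro-1-benzofuran-3-yl acetate | C=C(C)[C@H]1Oc2ccc(I)cc2[C@@H]1OC(C)=O | intermediate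
7 | angelic acid, (2Z)-2-methylbut-2-enoic acid | C/C=C(/C)C(=O)O | starting material
8 | 1-chloroethyl chlorosulfate | CC(Cl)OS(=O)(=O)Cl | starting material
9 | racemic 1-chloroethyl (2Z)-2-methylbut-2-enoate | C/C=C(/C)C(=O)OC(C)Cl | intermediate
10 | (1R)-1-[(2R,3S)-3-acetoxy-2-(prop-1-en-2-yl)-2,3-dihydro-1-benzofuran-5-yl]ethyl (2Z)-2-methylbut-2-enoate | C=C(C)[C@H]1Oc2ccc([C@@H](C)OC(=O)/C(C)=C\C)cc2[C@@H]1OC(C)=O | intermediate
11 | (1R)-1-[(2R,3S)-3-acetoxy-2-(3-hydroxyprop-1-en-2-yl)-2,3-dihydro-1-benzofuran-5-yl]ethyl (2Z)-2-methylbut-2-enoate | C=C(CO)[C@H]1Oc2ccc([C@@H](C)OC(=O)/C(C)=C\C)cc2[C@@H]1OC(C)=O | intermediate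
12 | (1R)-1-[(2R,3S)-3-acetoxy-2-(3-oxoprop-1-en-2-yl)-2,3-dihydro-1-benzofuran-5-yl]ethyl (2Z)-2-methylbut-2-enoate | C=C(C=O)[C@H]1Oc2ccc([C@@H](C)OC(=O)/C(C)=C\C)cc2[C@@H]1OC(C)=O | target

**Step count.** Total: 8 steps. Longest linear sequence: 7 steps (steps 1, 2, 3, 4, 6, 7, 8 from compound 1).

**Steps most likely to fail**

Step 6. The radical capture at nickel may give poor enantiofacial control, or homo-coupling and reduction of the aryl iodide may outrun the cross-coupling. The fallback builds the benzylic centre by polar chemistry, sets out from 6 and comes back at 10. Stille coupling of 6 with tributyl(1-ethoxyvinyl)stannane (Pd(PPh3)4, CuI, DMF, 50 °C) gives the enol ether (2R,3S)-5-(1-ethoxyethenyl)-2-(prop-1-en-2-yl)-2,3-dihydro-1-benzofuran-3-yl acetate F1. Work-up with dilute aqueous oxalic acid hydrolyses it to the methyl ketone (2R,3S)-5-acetyl-2-(prop-1-en-2-yl)-2,3-dihydro-1-benzofuran-3-yl acetate F2. Noyori transfer hydrogenation (RuCl(p-cymene)[(R,R)-TsDPEN], HCO2H/Et3N) should give (2R,3S)-5-[(1R)-1-hydroxyethyl]-2-(prop-1-en-2-yl)-2,3-dihydro-1-benzofuran-3-yl acetate F3. Yamaguchi esterification of F3 with angelic acid 7 (2,4,6-trichlorobenzoyl chloride, Et3N, DMAP, toluene) returns to 10.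

Step 7. Selenium may also attack the angelate methyl groups or the C2–H, the Z ester may isomerise, or the benzylic esters may solvolyse during the oxidation of the fully assembled molecule. The fallback moves the oxidation in front of the coupling, sets out from 6 and comes back at 11. Compound 6 is hydroxylated (SeO2, t-BuOOH, CH2Cl2) to (2R,3S)-2-(3-hydroxyprop-1-en-2-yl)-5-iodo-2,3-dihydro-1-benzofuran-3-yl acetate F4. Silylation (TBSCl, imidazole, DMF) gives (2R,3S)-2-[3-(tert-butyldimethylsilyloxy)prop-1-en-2-yl]-5-iodo-2,3-dihydro-1-benzofuran-3-yl acetate F5. Coupling with 9 under the conditions of step 6 gives (1R)-1-[(2R,3S)-3-acetoxy-2-[3-(tert-butyldimethylsilyloxy)prop-1-en-2-yl]-2,3-dihydro-1-benzofuran-5-yl]ethyl (2Z)-2-methylbut-2-enoate F6. Desilylation (HF·pyridine, THF, 0 °C) rejoins the route at 11.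

Step 4. The activated benzylic oxygen may be lost by elimination to the aromatic benzofuran, or by ionisation at C3, before the weakly acidic acetic acid is delivered. The fallback separates inversion from acetylation, sets out from 5 and comes back at 6. Mitsunobu reaction of 5 with the more acidic 4-nitrobenzoic acid (PPh3, DIAD, toluene, −20 °C) gives (2R,3S)-5-iodo-2-(prop-1-en-2-yl)-2,3-dihydro-1-benzofuran-3-yl 4-nitrobenzoate F7. Methanolysis (K2CO3, MeOH, 0 °C) gives the trans alcohol (2R,3S)-5-iodo-2-(prop-1-en-2-yl)-2,3-dihydro-1-benzofuran-3-ol F8. Acetylation (Ac2O, pyridine, DMAP) returns to 6.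

**Further compounds**
F1 | step 6 | (2R,3S)-5-(1-ethoxyethenyl)-2-(prop-1-en-2-yl)-2,3-dihydro-1-benzofuran-3-yl acetate | C=C(C)[C@H]1Oc2ccc(C(=C)OCC)cc2[C@@H]1OC(C)=O
F2 | step 6 | (2R,3S)-5-acetyl-2-(prop-1-en-2-yl)-2,3-dihydro-1-benzofuran-3-yl acetate | C=C(C)[C@H]1Oc2ccc(C(C)=O)cc2[C@@H]1OC(C)=O
F3 | step 6 | (2R,3S)-5-[(1R)-1-hydroxyethyl]-2-(prop-1-en-2-yl)-2,3-dihydro-1-benzofuran-3-yl acetate | C=C(C)[C@H]1Oc2ccc([C@@H](C)O)cc2[C@@H]1OC(C)=O
F4 | step 7 | (2R,3S)-2-(3-hydroxyprop-1-en-2-yl)-5-iodo-2,3-dihydro-1-benzofuran-3-yl acetate | C=C(CO)[C@H]1Oc2ccc(I)cc2[C@@H]1OC(C)=O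
F5 | step 7 | (2R,3S)-2-[3-(tert-butyldimethylsilyloxy)prop-1-en-2-yl]-5-iodo-2,3-dihydro-1-benzofuran-3-yl acetate | C=C(CO[Si](C)(C)C(C)(C)C)[C@H]1Oc2ccc(I)cc2[C@@H]1OC(C)=O
F6 | step 7 | (1R)-1-[(2R,3S)-3-acetoxy-2-[3-(tert-butyldimethylsilyloxy)prop-1-en-2-yl]-2,3-dihydro-1-benzofuran-5-yl]ethyl (2Z)-2-methylbut-2-enoate | C=C(CO[Si](C)(C)C(C)(C)C)[C@H]1Oc2ccc([C@@H](C)OC(=O)/C(C)=C\C)cc2[C@@H]1OC(C)=O
F7 | step 4 | (2R,3S)-5-iodo-2-(prop-1-en-2-yl)-2,3-dihydro-1-benzofuran-3-yl 4-nitrobenzoate | C=C(C)[C@H]1Oc2ccc(I)cc2[C@@H]1OC(=O)c1ccc(cc1)[N+](=O)[O-]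
F8 | step 4 | (2R,3S)-5-iodo-2-(prop-1-en-2-yl)-2,3-dihydro-1-benzofuran-3-ol | C=C(C)[C@H]1Oc2ccc(I)cc2[C@@H]1O
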